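At early times the gamma run moves well, with 74.0% of the substrate left at 8.00 min. Between 40.0 min and 60.0 min, however, substrate moves by 0.4 percentage points against a scatter of 0.5 points, so gamma has slowed sharply, though these two readings can't tell me whether it has stopped.

| flask | substrate | coupling partner | temperature | remark | time |
|---|---|---|---|---|---|
| theta | 1 M | 0.69 M | 20 °C | run made earlier |  |
| gamma | 1 M | 0.69 M | 35 °C | run made earlier |  |
| grey | 1.0 M | 0.500 M | 35 °C |  | 2.0 h |
| amber | 1.0 M | 2.00 M | 35 °C |  | 2.0 h |
| violet | 1.0 M | 1.00 M | 35 °C |  | 2.0 h |
| blue | 1.0 M | 3.00 M | 35 °C |  | 2.0 h |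
| teal | 1.0 M | 0.600 M | 35 °C |  | 2.0 h |

| run | time / min | bis adduct / % | substrate / % |
|---|---|---|---|
| theta | 15.0 | 2.2 | 81.3 |
| theta | 40.0 | 6.4 | 65.5 |
| theta | 80.0 | 10.7 | 58.1 |
| theta | 120 | 12.0 | 54.1 |
| gamma | 8.00 | 4.0 | 74.0 |
| gamma | 20.0 | 8.6 | 61.5 |
| gamma | 40.0 | 11.5 | 56.7 |
| gamma | 60.0 | 12.1 | 56.3 |

(readings scatter by 0.5 percentage points)

1. the flasks by amount of bis adduct, in percent of the substrate charged, highest first, at 2.0 h (grey / amber / violet / blue / teal)
2. the same order at 25 min (grey / amber / violet / blue / teal)
3. the amount of bis adduct, in percent of the substrate charged of the flask you put first, at 2.0 h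
4. the amount of bis adduct, in percent of the substrate charged of the flask you put last, at 2.0 h



I count partner. Substrate that is gone and isn't bis adduct I take to carry one partner, as single product, so gamma has built in 0.558 M of its 0.69 M. The other 0.132 M I call wasted, on my assumption that gamma builds in little more after its last reading, which gives 0.237, the waste number: partner lost for each partner built in, at gamma's charge.

I assume partner destroys itself two at a time, so this number grows in proportion to c(coupling partner). Dividing the charge by one plus the scaled waste number, and then by the two places on each substrate, gives the filling. Gamma's filling is 0.279, and its bis adduct equals that filling raised to the power 1.65.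

Theta at 20 °C tests this. Its last filling of 0.289 gives 12.9% against 12.0% read. But the highest reading is 12.1%, so the rule hasn't seen bis adduct at high filling, and my top figure is the weak one.

The filling climbs with the charge, so I rank blue, amber, violet, teal, grey at both times. Blue has a filling of 0.739, which gives 60.7%, and grey has 0.213, which gives 7.80%.

The forecast gives blue > amber > violet > teal > grey at 2.0 h and blue > amber > violet > teal > grey at 25 min, with 81% first and 6.8% last, higher than mine at the top, on the view that the stall “suggests a dying catalyst”.

The flasks give blue > amber > violet > teal > grey at 2.0 h and blue > amber > violet > teal > grey at 25 min, with 38.0% in blue and 7.52% in grey.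

    substrate + coupling partner → single product (k = 0.00136 M⁻¹ s⁻¹, Ea = 59.0 kJ mol⁻¹)
    coupling partner + single product → bis adduct (k = 0.00157 M⁻¹ s⁻¹, Ea = 61.0 kJ mol⁻¹)
    2 coupling partner → self-condensation product (k = 3.35 × 10⁻⁴ M⁻¹ s⁻¹, Ea = 84.0 kJ mol⁻¹)
    coupling partner + bis adduct → over-reaction product (k = 8.22 × 10⁻⁴ M⁻¹ s⁻¹, Ea = 76.0 kJ mol⁻¹)
    (constants at 35 °C)

Blue holds 38.0% bis adduct and 27.2% over-reaction product, together 65.2% against the 60.7% I read off the filling, and its coupling partner, the limiting reagent, stands at 0.0507% of its own charge. The same waste number, 0.237, on the neighbour of blue charged with 1.2 M gives a filling of 0.425 and so 24.4% bis adduct. That neighbour holds 22.0% bis adduct and 5.36% over-reaction product at 2.00 h, with 38.4% of its substrate left.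

The earlier runs and the new flask were computed on assumed constants, and the scatter is random.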